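Compound numbers are those of the steps below. Flavanone numbering is used for the skeleton throughout: ring C is O1, C2, C3, C4; ring A is C4a to C8a; ring B is C1' to C6'.

## Analysis of the target

The target is a pentacyclic bridged hemiketal. Ring A is fully substituted (5-OMe, a 2,2-dimethylpyran fused at C6/O7, 8-prenyl). Ring C is a dihydropyran, and one ortho oxygen of ring B is bonded to C4, which also carries OH. C2 and C4 are therefore the bridgeheads of a dioxabicyclo[3.3.1]nonane.

By CIP analysis of the structure both centres are R. Their relative configuration is forced by the bridge, so only C2 has to be controlled; C4 follows when the hemiketal closes.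

The sensitive groups are:
- the hemiketal;
- the prenyl and chromene double bonds, which rule out hydrogenation, free halogen and strong acid;
- the open flavanone, whose C2 is lost by retro-oxa-Michael opening in base;
- the C2–O1 benzylic ether, which is activated toward ionisation by the two ortho oxygens of ring B.

The difficulty is to set one benzylic ether stereocentre next to a di-ortho-oxygenated aryl ring and keep it to the end. The strategy rests on C3: it is a bare methylene between C2 and C4, and if those two carbons are bonded directly the skeleton becomes a flat, achiral 2-aryl-3-oxybenzofuran.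

## Retrosynthetic reasoning

**18 to 16.** The C4–O bond to ring B is a ring-chain tautomerism, so 18 is the closed form of the dihydroxyflavanone 17. The bridge can close on one face only, so nothing is needed beyond C2. Masking both ring B phenols as acetals gives 16 and keeps them out of the base, zinc and silylation chemistry.

**16 to 14.** C2 and C4 are reconnected, which turns the C3 methylene into the apex of a cyclopropanol 15, handled as its silyl ether 14. The cut is made here because it replaces the labile tertiary C2–H centre by a quaternary carbon that cannot epimerise. Forward, the alkoxide must break C2–C4 and not C3–C4, and the proton must enter C2 opposite the leaving C4, so that (2S) in 14 becomes (2R) in 16.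

**14 to 13.** Removing C3 (bonds C3–C2 and C3–C4) leaves the aromatic 3-silyloxybenzofuran 13, which has no stereocentre. All stereochemistry is thus created in one face-selective methylene transfer to an enol ether. The forward step must choose one enantiotopic face and must prefer this double bond over the prenyl and chromene alkenes.

**13 to 10.** Enol ether 13 comes from ketone 12. Cutting O1–C2 of 12 gives a phenol and an α-leaving group, the bromo ketone 11, made from deoxybenzoin 10. The α-carbon must be oxidised without electrophilic halogen in solution, because the ortho-prenyl phenol and the alkenes would react; a halophilic bromine donor acting only on the enolate achieves this.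

**10 to 6 and 8.** The bond between the α-carbon and C1' is cut, giving methyl ketone 6 and aryl bromide 8, joined by palladium-catalysed enolate arylation. The ring A phenol is masked in 6 and 9 by a fluoride-labile acetal that can be removed without touching the ring B acetals.

**6 to 1, 2, 4; 8 to 7.** The pyran ring of 5 is cut to the phenol 3 and enal 4. The prenyl group of 3 is cut to 1 and 2. The prenyl group goes on first because the carbon between the two hydroxyls is the more reactive; it then blocks that site so the pyran can only form on the other side. Bromide 8 is the bis-acetal of 7.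

## Alternatives that were turned down

**Alternative 1:** Ring A is disconnected at C4a–C5 and de-aromatised, leaving a chiral dihydropyranone A2 with a prenylated β-keto ester chain on C8a. In the forward key step the extended enolate of A2 attacks the ester through C4a and the new ring aromatises to flavanone A1.
- For: C2 is set early on a small pyranone by well-established asymmetric catalysis, and the ring closure never touches it. On this point it is stronger than the chosen route, whose stereocentre depends on a new method.
- Against: A1 still lacks the pyran ring and the 5-O-methyl group. Methylating the chelated 5-OH needs base on a flavanone whose C2 is base-labile. In A2 the methylene between ketone and ester is more acidic than the position that must be deprotonated. A2 itself needs a long chain synthesis.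
- Comparison: the chosen route puts every ring A substituent on a robust acetophenone before any stereocentre exists and is shorter.

**Alternative 2:** Ring C is disconnected at C2–C3, leading back to the 4-methylene benzodioxine A4, an enol acetal of a salicylate. A chiral aluminium Lewis acid ionises the acetal, and the tethered enolate recombines with the oxocarbenium ion through C3 to give flavanone A3.
- For: the flavanone forms without base, and the allyl ethers of A3 come off under neutral palladium catalysis. That is gentler than the final acid step of the chosen route.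
- Against: the oxocarbenium ion is planar and strongly stabilised by ring B, so it is long-lived and the acetal configuration is lost; selectivity would have to come from a loosely bound chiral counter-ion. The Lewis acid also meets two alkenes prone to cation-olefin reactions. The ring A salicylic acid needed for A4 is less accessible than acetophenone 1.
- Comparison: the chosen route creates the stereocentre in a concerted addition and stores it in a quaternary carbon.

**Alternative 3:** Ring B is replaced by cyclohexane-1,3-dione A7 and the bond C2–C1' is cut, leading to the tricyclic chromone A6. Silylation of A6 gives a benzopyrylium ion, A7 adds to C2 through its central carbon, and its enol oxygen closes onto C4 to give the bridged hemiketal A5.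
- For: it is the shortest route, needs no protecting groups, and builds the bridged bicycle directly. On step economy it is clearly stronger than the chosen route.
- Against: addition of a 1,3-dione is reversible, which threatens the configuration at C2. A5 must then be dehydrogenated to the phenol in the presence of a chromene, a prenyl group and a benzylic C2–H, all of which are sensitive to the oxidants that aromatise cyclohexenones.
- Comparison: the chosen route brings ring B in at the aromatic oxidation level and needs no late oxidation.

Key step: step 9

## Route

Remark on the chemistry: the free dihydroxyflavanone 17 is assumed to close spontaneously to hemiketal 18, the tautomer in which the target is drawn. The facial sense of the dipeptide-zinc carbenoid on this substrate cannot be derived beforehand; one calibration run settles the choice of ligand enantiomer.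

Step 1
Reactants: 1 1-(2,4-dihydroxy-6-methoxyphenyl)ethanone; 2 1-bromo-3-methylbut-2-ene
Product: 3 1-[2,4-dihydroxy-6-methoxy-3-(3-methylbut-2-enyl)phenyl]ethanone
Conditions: 10% aq KOH, 0 °C to rt
Reagents that add atoms: none
Why: C-alkylation of the ambident phenoxide in water (nuclear prenylation), where hydrogen bonding to oxygen favours attack through carbon. The chelated 2'-hydroxy ketone fixes enol character in the C3'–C4' bond, so C3', flanked by both oxygens, should be the main site; C5' and O-alkylated isomers are removed by chromatography.

Step 2
Reactants: 3 1-[2,4-dihydroxy-6-methoxy-3-(3-methylbut-2-enyl)phenyl]ethanone; 4 3-methylbut-2-enal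
Product: 5 1-[7-hydroxy-5-methoxy-2,2-dimethyl-8-(3-methylbut-2-enyl)-2H-chromen-6-yl]ethanone
Conditions: ethylenediammonium diacetate (cat.), xylene, 140 °C
Reagents that add atoms: none
Why: Knoevenagel-type condensation of the enal at the only free ortho carbon of the 4'-phenol gives an ortho-quinone methide, which closes by oxa-6π electrocyclisation to the 2,2-dimethylchromene. The other ortho position is blocked by prenyl and the chelated phenol has no free ortho carbon, so one chromene only can form.

Step 3
Reactants: 5 1-[7-hydroxy-5-methoxy-2,2-dimethyl-8-(3-methylbut-2-enyl)-2H-chromen-6-yl]ethanone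
Product: 6 1-[5-methoxy-2,2-dimethyl-8-(3-methylbut-2-enyl)-7-{[2-(trimethylsilyl)ethoxy]methoxy}-2H-chromen-6-yl]ethanone
Conditions: NaH, DMF, 0 °C; SEMCl, 0 °C to rt
Reagents that add atoms: 2-(trimethylsilyl)ethoxymethyl chloride, C[Si](C)(C)CCOCCl
Why: Williamson etherification of the chelated phenoxide. The SEM acetal is inert to the strong base of the arylation and is later cleaved by fluoride, a mechanism that leaves MOM ethers alone.

Step 4
Reactants: 7 2-bromobenzene-1,3-diol
Product: 8 2-bromo-1,3-bis(methoxymethoxy)benzene
Conditions: MOMCl, iPr2NEt, CH2Cl2, 0 °C to rt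
Reagents that add atoms: chloromethyl methyl ether, COCCl
Why: Standard acetal protection of both phenols. MOM ethers tolerate alkoxide and amide bases and the zinc carbenoid, and their oxygens can coordinate zinc next to the enol ether.

Step 5
Reactants: 6 1-[5-methoxy-2,2-dimethyl-8-(3-methylbut-2-enyl)-7-{[2-(trimethylsilyl)ethoxy]methoxy}-2H-chromen-6-yl]ethanone; 8 2-bromo-1,3-bis(methoxymethoxy)benzene
Product: 9 2-[2,6-bis(methoxymethoxy)phenyl]-1-[5-methoxy-2,2-dimethyl-8-(3-methylbut-2-enyl)-7-{[2-(trimethylsilyl)ethoxy]methoxy}-2H-chromen-6-yl]ethanone
Conditions: Pd2(dba)3 (cat.), XPhos, NaOtBu, toluene, 80 °C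
Reagents that add atoms: none
Why: Palladium-catalysed α-arylation of the methyl ketone enolate; the bulky biarylphosphine promotes oxidative addition of the electron-rich di-ortho-substituted bromide and the reductive elimination. The methyl group is the only enolisable position, and the hindered, more acidic product enolate should not arylate again.

Step 6
Reactants: 9 2-[2,6-bis(methoxymethoxy)phenyl]-1-[5-methoxy-2,2-dimethyl-8-(3-methylbut-2-enyl)-7-{[2-(trimethylsilyl)ethoxy]methoxy}-2H-chromen-6-yl]ethanone
Product: 10 2-[2,6-bis(methoxymethoxy)phenyl]-1-[7-hydroxy-5-methoxy-2,2-dimethyl-8-(3-methylbut-2-enyl)-2H-chromen-6-yl]ethanone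
Conditions: Bu4NF, H2NCH2CH2NH2, THF, 60 °C, degassed; aq NH4Cl
Reagents that add atoms: none
Why: Fluoride attacks silicon and the SEM group fragments to ethene, formaldehyde and the phenoxide; the MOM acetals carry no silicon and stay. Ethylenediamine binds the formaldehyde so that it cannot hydroxymethylate the benzylic ketone.

Step 7
Reactants: 10 2-[2,6-bis(methoxymethoxy)phenyl]-1-[7-hydroxy-5-methoxy-2,2-dimethyl-8-(3-methylbut-2-enyl)-2H-chromen-6-yl]ethanone
Product: 12 2-[2,6-bis(methoxymethoxy)phenyl]-4-methoxy-7,7-dimethyl-9-(3-methylbut-2-enyl)-7H-furo[3,2-g]chromen-3(2H)-one (racemic), via alpha-bromo ketone 11 (not isolated)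
Conditions: LiN(SiMe3)2 (2.1 equiv), THF, −78 °C; BrCCl2CCl2Br (1.0 equiv), −78 to 0 °C; aq NH4Cl
Reagents that add atoms: none
Why: The phenoxide-enolate dianion takes bromine at carbon from 1,2-dibromotetrachloroethane by halophilic transfer; this donor reacts with carbanions only, so the alkenes and the ortho-prenyl phenoxide are not brominated. On warming, the phenoxide displaces the benzylic α-keto bromide in a 5-exo-tet Williamson closure; the new C2 centre is racemic and is erased in step 8.

Step 8
Reactants: 12 2-[2,6-bis(methoxymethoxy)phenyl]-4-methoxy-7,7-dimethyl-9-(3-methylbut-2-enyl)-7H-furo[3,2-g]chromen-3(2H)-one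
Product: 13 {2-[2,6-bis(methoxymethoxy)phenyl]-4-methoxy-7,7-dimethyl-9-(3-methylbut-2-enyl)-7H-furo[3,2-g]chromen-3-yl}oxy(trimethyl)silane
Conditions: LiN(SiMe3)2, THF, −78 °C; Me3SiCl, −78 to 0 °C; pentane, filtration under argon
Reagents that add atoms: chlorotrimethylsilane, C[Si](C)(C)Cl
Why: Deprotonation of the acidic C2–H gives an aromatic benzofuran-3-olate, which the hard silyl chloride takes at oxygen because C2 is hindered. Non-aqueous isolation keeps the labile trimethylsilyl enol ether intact.

Step 9
Reactants: 13 {2-[2,6-bis(methoxymethoxy)phenyl]-4-methoxy-7,7-dimethyl-9-(3-methylbut-2-enyl)-7H-furo[3,2-g]chromen-3-yl}oxy(trimethyl)silane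
Product: 14 (2S,3S)-2,3-methano-2,3-dihydro derivative of 13: a CH2 bridges C2 and C3 of the former furan ring, with the aryl group on C2 and Me3SiO on C3 cis on the ring-fusion carbons
Conditions: Et2Zn, CH2I2, Boc-Val-Pro-OMe (L,L or D,D, whichever enantiomer delivers (2S,3S)-14), CH2Cl2, −40 to −20 °C; Et3N, aq NaHCO3
Reagents that add atoms: diiodomethane, ICI
Why: Proposed new method: the N-zincated dipeptide carries an iodomethylzinc unit that transfers CH2 to the furan C2=C3 bond of 13 (C2 and C4 in flavanone numbering) through the concerted butterfly transition state of the Simmons–Smith reaction, both C–C bonds forming on one face. The closest known reaction is the asymmetric Simmons–Smith cyclopropanation of trimethylsilyl enol ethers of aryl ketones with such a dipeptide-bound zinc carbenoid; what is new is an enol ether that is tetrasubstituted and part of a furan ring. The cyclopropane closes by [2+1] addition across an endocyclic bond, so it is necessarily cis-fused to the dihydrofuran. Both new centres (quaternary 2S and 3S) arise in this one event and their absolute sense is set by the chiral ligand on zinc, because 13 is achiral and ring B, standing perpendicular, shields both faces alike. The step needs chemoselectivity over the prenyl and chromene alkenes: the electrophilic carbenoid prefers the double bond bearing two oxygen donors, the MOM oxygens beside C2 can hold zinc close to it, and only a slight excess of carbenoid is used at low temperature. The loss of furan aromaticity is small and is offset by the high nucleophilicity of the enol ether. The product is quenched under basic conditions because acid would open it toward the 2-methylbenzofuranone.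

Step 10
Reactants: 14 (2S,3S)-2,3-methano-2,3-dihydro derivative of 13
Product: 16 (2R)-2-[2,6-bis(methoxymethoxy)phenyl]-5-methoxy-8,8-dimethyl-10-(3-methylbut-2-enyl)-2,3-dihydro-4H,8H-pyrano[3,2-g]chromen-4-one, via cyclopropanol 15 (not isolated)
Conditions: K2CO3 (0.3 equiv), MeOH/THF, −20 to 0 °C; pH 7 phosphate buffer
Reagents that add atoms: none
Why: Methanolysis of the silyl ether gives the cyclopropoxide, which undergoes base-induced homoketonisation: the shared C2–C4 bond breaks toward the carbon that best carries negative charge (benzylic and aryloxy-substituted), and this also relieves the bicyclic strain. Methanol protonates C2 from the rear of the breaking bond (SE2, inversion), so the 2S quaternary centre becomes the 2R tertiary centre. Catalytic carbonate at or below 0 °C limits enolisation and retro-oxa-Michael opening of the flavanone.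

Step 11
Reactants: 16 (2R)-2-[2,6-bis(methoxymethoxy)phenyl]-5-methoxy-8,8-dimethyl-10-(3-methylbut-2-enyl)-2,3-dihydro-4H,8H-pyrano[3,2-g]chromen-4-one
Product: 18 target CNP0170313.2: the (2R,4R) bridged hemiketal in which one ortho oxygen of ring B is bonded to C4 and C4 carries OH, via 2',6'-dihydroxyflavanone 17 (not isolated)
Conditions: 3 M aq HCl, THF, 40 °C
Reagents that add atoms: none
Why: Acid hydrolysis of both aryl MOM acetals; a freed ortho phenol then adds to the C4 ketone on the only face the bridge allows, so C2 dictates the 4R hemiketal centre. Ring A has no free phenol next to the prenyl group, so acid-induced chroman formation is excluded, and water as co-solvent prevents ketal exchange.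

## Compound list

1 | 1-(2,4-dihydroxy-6-methoxyphenyl)ethanone | CC(=O)c1c(O)cc(O)cc1OC | starting material
2 | 1-bromo-3-methylbut-2-ene | CC(C)=CCBr | starting material
3 | 1-[2,4-dihydroxy-6-methoxy-3-(3-methylbut-2-enyl)phenyl]ethanone | CC(=O)c1c(O)c(CC=C(C)C)c(O)cc1OC | intermediate
4 | 3-methylbut-2-enal | CC(C)=CC=O | starting material
5 | 1-[7-hydroxy-5-methoxy-2,2-dimethyl-8-(3-methylbut-2-enyl)-2H-chromen-6-yl]ethanone | CC(=O)c1c(O)c(CC=C(C)C)c2OC(C)(C)C=Cc2c1OC | intermediate
6 | SEM ether of 5 | CC(=O)c1c(OCOCC[Si](C)(C)C)c(CC=C(C)C)c2OC(C)(C)C=Cc2c1OC | intermediate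
7 | 2-bromobenzene-1,3-diol | Oc1cccc(O)c1Br | starting material
8 | 2-bromo-1,3-bis(methoxymethoxy)benzene | COCOc1cccc(OCOC)c1Br | intermediate
9 | SEM-protected deoxybenzoin | COCOc1cccc(OCOC)c1CC(=O)c1c(OCOCC[Si](C)(C)C)c(CC=C(C)C)c2OC(C)(C)C=Cc2c1OC | intermediate
10 | deoxybenzoin with free ring A phenol | COCOc1cccc(OCOC)c1CC(=O)c1c(O)c(CC=C(C)C)c2OC(C)(C)C=Cc2c1OC | intermediate
11 | alpha-bromo ketone of 10 (racemic; lithium phenoxide in the flask) | COCOc1cccc(OCOC)c1C(Br)C(=O)c1c(O)c(CC=C(C)C)c2OC(C)(C)C=Cc2c1OC | intermediate (not isolated)
12 | 2-[2,6-bis(methoxymethoxy)phenyl]-4-methoxy-7,7-dimethyl-9-(3-methylbut-2-enyl)-7H-furo[3,2-g]chromen-3(2H)-one (racemic) | COc1c2C=CC(C)(C)Oc2c(CC=C(C)C)c2OC(c3c(OCOC)cccc3OCOC)C(=O)c12 | intermediate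
13 | trimethylsilyl enol ether of 12 (3-silyloxybenzofuran) | COc1c2C=CC(C)(C)Oc2c(CC=C(C)C)c2oc(-c3c(OCOC)cccc3OCOC)c(O[Si](C)(C)C)c12 | intermediate
14 | (2S,3S)-silyloxycyclopropane fused to the dihydrofuran | COc1c2C=CC(C)(C)Oc2c(CC=C(C)C)c2O[C@]3(c4c(OCOC)cccc4OCOC)C[C@]3(O[Si](C)(C)C)c12 | intermediate
15 | (2S,3S)-cyclopropanol | COc1c2C=CC(C)(C)Oc2c(CC=C(C)C)c2O[C@]3(c4c(OCOC)cccc4OCOC)C[C@]3(O)c12 | intermediate (not isolated)
16 | (2R)-flavanone, ring B as bis-MOM ether | COc1c2C=CC(C)(C)Oc2c(CC=C(C)C)c2O[C@@H](c3c(OCOC)cccc3OCOC)CC(=O)c12 | intermediate
17 | (2R)-2',6'-dihydroxyflavanone | COc1c2C=CC(C)(C)Oc2c(CC=C(C)C)c2O[C@@H](c3c(O)cccc3O)CC(=O)c12 | intermediate (not isolated)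
18 | CNP0170313.2, (2R,4R) bridged hemiketal | COc1c2c(c(CC=C(C)C)c3c1[C@@]1(O)C[C@@H](O3)c3c(O)cccc3O1)OC(C)(C)C=C2 | target

## Step count and risks

Total: 11 steps. Longest linear sequence: 10 steps (1, 2, 3, 5, 6, 7, 8, 9, 10, 11) from compound 1; step 4 is the one-step branch from 7.

**Step 9 (key step, new method).** The most likely failures are three. Methylene may be transferred to the prenyl or chromene double bond. The tetrasubstituted enol ether may react too slowly, because ring B shields both faces and the furan must be dearomatised. The ligand may discriminate the two faces poorly on a substrate outside its known range. The fallback uses known chemistry, sets out from 5 and 8 and rejoins at 16. Bromine-lithium exchange on 8 (n-BuLi, THF, −78 °C) and formylation with DMF gives 2,6-bis(methoxymethoxy)benzaldehyde F1. Claisen–Schmidt condensation of F1 with 5 (KOH, EtOH) gives the 2'-hydroxychalcone F2. NaOAc in refluxing EtOH closes it by oxa-Michael addition to the racemic flavanone F3. Chromatography on a chiral stationary phase delivers 16; the (S)-enantiomer F4 can be re-equilibrated through F2 and recycled.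

**Step 10.** Two processes threaten it. The external C3–C4 bond may cleave instead, leading to ring contraction to a 2-methylbenzofuranone. The product may also lose configuration by reversible retro-oxa-Michael opening while base is present. The fallback sets out from 14 and rejoins at 16. Buffered fluoride (Bu4NF, AcOH, THF, −20 °C) releases cyclopropanol 15, which is isolated. One-electron oxidation with Mn(pic)3 (trivalent manganese) in DMF in the presence of Bu3SnH gives the alkoxy radical, which cleaves the shared bond toward the tertiary benzylic, oxygen-substituted C2 radical. Hydrogen transfer then gives the racemic flavanone F5. Resolution on a chiral stationary phase returns 16 and sets aside the (S)-enantiomer F6.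

**Step 5.** Oxidative addition and reductive elimination may be slow because the bromide is di-ortho-substituted and electron-rich and the ketone is hindered; reduction of the bromide would then compete. The fallback sets out from 6 and 8 and rejoins at 9. Claisen condensation of 6 with dimethyl carbonate (NaH, THF) gives the β-keto ester F7. Bromide 8 is converted (n-BuLi, then B(OiPr)3, aqueous work-up) to the boronic acid F8 and then with Pb(OAc)4 and catalytic Hg(OAc)2 to the aryllead triacetate F9. F9 arylates F7 at the central carbon (pyridine, CHCl3, 50 °C) to give F10. Krapcho decarboxylation (LiCl, wet DMSO, 130 °C) then gives 9.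

**Step 7.** Proton exchange between the bromo ketone and unreacted enolate may lead to double bromination, and ring closure at the hindered benzylic carbon may be slow. The fallback sets out from 10 and rejoins at 12. Regitz diazo transfer (4-acetamidobenzenesulfonyl azide, DBU, MeCN) gives the α-diazo ketone F11. Rh2(OAc)4 in CH2Cl2 then generates the carbene, which inserts into the neighbouring phenol O–H bond to close the five-membered ring.

**Step 1.** Alkylation may occur at C5', at oxygen, or twice, because the phenoxide is ambident and has two activated ring carbons. The fallback sets out from 1 and rejoins at 3. The free 4'-OH is alkylated selectively with 3-chloro-3-methylbut-1-yne (K2CO3, KI, CuI, acetone) to the propargyl ether F12. Semi-hydrogenation over Pd/CaCO3 poisoned with Pb(OAc)2 (Lindlar catalyst, quinoline, H2) gives the 1,1-dimethylallyl ether F13. Heating in toluene brings about an aromatic Claisen rearrangement, which delivers the normal prenyl group to C3', the carbon joined to C4' by the bond of higher double-bond character.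

## Further compounds

F1 | step 9 | 2,6-bis(methoxymethoxy)benzaldehyde | COCOc1cccc(OCOC)c1C=O
F2 | step 9 | (E)-3-[2,6-bis(methoxymethoxy)phenyl]-1-[7-hydroxy-5-methoxy-2,2-dimethyl-8-(3-methylbut-2-enyl)-2H-chromen-6-yl]prop-2-en-1-one | COCOc1cccc(OCOC)c1/C=C/C(=O)c1c(O)c(CC=C(C)C)c2OC(C)(C)C=Cc2c1OC
F3 | step 9 | racemic flavanone, ring B as bis-MOM ether | COc1c2C=CC(C)(C)Oc2c(CC=C(C)C)c2OC(c3c(OCOC)cccc3OCOC)CC(=O)c12
F4 | step 9 | (2S)-enantiomer of 16 | COc1c2C=CC(C)(C)Oc2c(CC=C(C)C)c2O[C@H](c3c(OCOC)cccc3OCOC)CC(=O)c12
F5 | step 10 | racemic flavanone, ring B as bis-MOM ether | COc1c2C=CC(C)(C)Oc2c(CC=C(C)C)c2OC(c3c(OCOC)cccc3OCOC)CC(=O)c12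
F6 | step 10 | (2S)-enantiomer of 16 | COc1c2C=CC(C)(C)Oc2c(CC=C(C)C)c2O[C@H](c3c(OCOC)cccc3OCOC)CC(=O)c12
F7 | step 5 | methyl 3-oxo-3-aryl-propanoate derived from 6 | COC(=O)CC(=O)c1c(OCOCC[Si](C)(C)C)c(CC=C(C)C)c2OC(C)(C)C=Cc2c1OC
F8 | step 5 | [2,6-bis(methoxymethoxy)phenyl]boronic acid | COCOc1cccc(OCOC)c1B(O)O
F9 | step 5 | [2,6-bis(methoxymethoxy)phenyl]lead triacetate | COCOc1cccc(OCOC)c1[Pb](OC(C)=O)(OC(C)=O)OC(C)=O
F10 | step 5 | methyl 2-[2,6-bis(methoxymethoxy)phenyl]-3-oxo-3-aryl-propanoate | COC(=O)C(c1c(OCOC)cccc1OCOC)C(=O)c1c(OCOCC[Si](C)(C)C)c(CC=C(C)C)c2OC(C)(C)C=Cc2c1OC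
F11 | step 7 | alpha-diazo ketone of 10 | COCOc1cccc(OCOC)c1C(=[N+]=[N-])C(=O)c1c(O)c(CC=C(C)C)c2OC(C)(C)C=Cc2c1OC
F12 | step 1 | 1-[2-hydroxy-6-methoxy-4-(2-methylbut-3-yn-2-yloxy)phenyl]ethanone | CC(=O)c1c(O)cc(OC(C)(C)C#C)cc1OC
F13 | step 1 | 1-[2-hydroxy-6-methoxy-4-(2-methylbut-3-en-2-yloxy)phenyl]ethanone | CC(=O)c1c(O)cc(OC(C)(C)C=C)cc1OC
A1 | alternative 1 | (2R)-5,7-dihydroxy-8-prenylflavanone, ring B as bis-MOM ether | Oc1cc(O)c(CC=C(C)C)c2c1C(=O)C[C@@H](O2)c1c(OCOC)cccc1OCOC
A2 | alternative 1 | methyl 4-{(2R)-2-[2,6-bis(methoxymethoxy)phenyl]-4-oxo-3,4-dihydro-2H-pyran-6-yl}-7-methyl-3-oxooct-6-enoate | COC(=O)CC(=O)C(CC=C(C)C)C1=CC(=O)C[C@@H](O1)c1c(OCOC)cccc1OCOC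
A3 | alternative 2 | (2R)-flavanone, ring B as bis-allyl ether | COc1c2c(c(CC=C(C)C)c3c1C(=O)C[C@@H](O3)c1c(OCC=C)cccc1OCC=C)OC(C)(C)C=C2
A4 | alternative 2 | 2-[2,6-bis(allyloxy)phenyl]-4-methylene-1,3-benzodioxine on ring A (racemic acetal) | COc1c2C=CC(C)(C)Oc2c(CC=C(C)C)c2OC(c3c(OCC=C)cccc3OCC=C)OC(=C)c12
A5 | alternative 3 | bridged hemiketal with ring B as a cyclohexenone | COc1c2c(c(CC=C(C)C)c3c1[C@@]1(O)C[C@@H](O3)C3=C(CCCC3=O)O1)OC(C)(C)C=C2
A6 | alternative 3 | 5-methoxy-8,8-dimethyl-10-(3-methylbut-2-enyl)-4H,8H-pyrano[3,2-g]chromen-4-one | COc1c2C=CC(C)(C)Oc2c(CC=C(C)C)c2occc(=O)c12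
A7 | alternative 3 | cyclohexane-1,3-dione | O=C1CCCC(=O)C1
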